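| setting | maple | birch | green | blue | teal |
|---|---|---|---|---|---|
| starting material | 0.50 M | 0.50 M | 0.50 M | 0.50 M | 0.50 M |
| reagent | 0.525 M | 0.525 M | 0.525 M | 0.525 M | 0.525 M |
| second substrate | 0.045 M | 0.13 M | 0.0500 M | 0.100 M | 0.200 M |
| protic impurity | 0.050 M | 0.050 M | 0.0500 M | 0.0500 M | 0.0500 M |
| remark | run made earlier | run made earlier |  |  |  |
| time |  |  | 3.0 min | 3.0 min | 3.0 min |

- maple (time / min: target / %): 0.250: 23.1; 0.333: 27.7; 0.500: 35.6; 0.833: 44.5; 1.33: 51.3; 2.00: 54.6; 3.00: 57.5
- birch (time / min: target / %): 0.250: 21.9; 0.333: 26.0; 0.500: 33.8; 0.833: 41.6; 1.33: 49.2; 2.00: 53.0; 3.00: 54.2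

(readings scatter by 0.5 percentage points)

- amount of target at the end, in percent of the starting material charged for green, blue, teal, in this order
- how that number moves from the first to the last of them (rises all the way / falls all the way / hardly changes / falls, then rises / rises, then falls)

- the earlier runs were read with a standard deviation of 0.5 percentage points
- "hardly changes" means that all values lie within two and a half points (for a concentration: within two and a half percent of the largest)

1. Take the last readings of the maple and birch runs as two ends and join them with a straight line: that was my bench rule for the new flasks green, blue and teal.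

2. From maple to birch, c(second substrate) rose from 0.045 M to 0.13 M, a step of 0.0850 M. The target at 3.00 min went from 57.5 % to 54.2 %, a drop of 3.3 percentage points, and each of the two readings carried a scatter of 0.5 points.

3. Dividing the drop by the step gave 0.388 M⁻¹. I called this the cost of second substrate, a sensitivity: the fraction of the starting material charged by which the target falls at equal time per M of second substrate added, the other charges held as in maple and birch.

4. Starting from maple and paying the cost, I reckoned 57.3 % for green, 55.4 % for blue and 51.5 % for teal, a row that falls all the way.

5. The line had readings under it up to birch. Green and blue lay between the two ends, but teal's c(second substrate) was 1.54 times birch's, so my teal value was an extrapolation beyond the runs.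

6. The forecast gave 57.2 %, 55.2 % and 51 %, with the shape falls all the way. Its teal stood below my 51.5 %, and of that point it said: “I shade teal slightly lower”.

    second substrate + protic impurity → quenched substrate (k = 0.410 M⁻¹ s⁻¹)
    second substrate + reagent ⇌ second product (K = 5.70 M⁻¹, k = 0.370 M⁻¹ s⁻¹)
    starting material + reagent ⇌ target (K = 6.00 M⁻¹, k = 0.0430 M⁻¹ s⁻¹)

Green, blue and teal gave 57.0 %, 55.5 % and 52.0 %, and the shape was falls all the way. At 3.00 min, teal still held 35.7 % of its reagent charge. I then paid the cost once more, over the step from blue to teal, starting from blue's result. That gave 51.6 % for teal, against the 52.0 % of the teal flask.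

(The readings were generated by integration with made-up constants; noise was put on by code.)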